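**Strategy**

The route rests on opening the lower pyran ring (O1''–C2''–C3''–C4'') of the catechol flavan at O1''–C2'' and C3''–C4''. Its unsubstituted C4'' methylene next to the cis C2''-aryl/C3''-oxygen pair is the imprint of a methylene o-quinone methide (O1''=C8a''–C4a''=C4'') and a Z-alkene. In one operation an inverse-demand oxa-[4+2] cycloaddition builds that ring, both bonds and both lower stereocentres on a finished upper unit. The precursor is the all-trans 4-arylflavan-3-ol whose C4 aryl group is a 4-benzyloxy-2-hydroxybenzyl alcohol, unmasked from an acetonide that carries the salicyl alcohol safely through coupling and hydroboration; its partner is a (Z)-2-arylvinyl acetate.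

Key step: step 12

Assumption: the (R)-ligand in step 2 is taken to give the 2S flavanone by analogy with cyclic enones, and the catalyst antipode is exchanged if the opposite sense is found. The sense of the acid in step 12 cannot be predicted; the enantiomer that leads to 20 is assigned by a test reaction.

Notes on structures:
- No structural error was found: the Z-alkene/2,3-cis correlation and the ring positions of the linking resorcinol are consistent.
- C4 of the upper unit reads 4S in every O-benzylated intermediate and 4R in the free phenol. The spatial arrangement is the same; the CIP ranking of the two aryl branches changes when the 7''-oxygen loses its benzyl group.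
- The upper 3-OH is carried free. It cannot reach C4'' within the molecule, and step 12 already tolerates the water it releases.

**Route**

Step 1
Reactants: 1 1-[4-(benzyloxy)-2-hydroxyphenyl]ethan-1-one
Product: 3 7-(benzyloxy)-4H-chromen-4-one, via enaminone 2 (not isolated)
Conditions: DMF-DMA, toluene, 100 °C; then conc. HCl, CH2Cl2, 40 °C
Reagents that add atoms: N,N-dimethylformamide dimethyl acetal, COC(OC)N(C)C
Why: Condensation of the methyl ketone with the amide acetal gives the enaminone, and acid-induced oxa-Michael addition with loss of dimethylamine closes the pyranone, which is the standard chromone annulation and leaves the benzyl ether untouched.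

Step 2
Reactants: 3 7-(benzyloxy)-4H-chromen-4-one; 4 [4-(benzyloxy)phenyl]boronic acid
Product: 5 (2S)-7-(benzyloxy)-2-[4-(benzyloxy)phenyl]chroman-4-one
Conditions: Pd(OCOCF3)2 (5 mol%), (R)-t-BuPyOx (6 mol%), NH4PF6 (30 mol%), H2O (5 equiv), ClCH2CH2Cl, 60 °C
Reagents that add atoms: none
Why: Palladium-catalysed asymmetric conjugate addition of an arylboronic acid to a chromone (Hayashi–Miyaura-type 1,4-addition with a pyridine-oxazoline ligand) sets C2 in the ligand-controlled migratory insertion, and the 2S flavanone has the spatial arrangement of the 2R flavan-3-ol.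

Step 3
Reactants: 5 (2S)-7-(benzyloxy)-2-[4-(benzyloxy)phenyl]chroman-4-one
Product: 6 (2S)-7-(benzyloxy)-2-[4-(benzyloxy)phenyl]-2H-chromen-4-yl trifluoromethanesulfonate
Conditions: Tf2O, 2,6-di-tert-butyl-4-methylpyridine, CH2Cl2, 0 °C to rt
Reagents that add atoms: triflic anhydride, O=S(=O)(OS(=O)(=O)C(F)(F)F)C(F)(F)F
Why: Enol triflate formation by O-sulfonylation of the ketone and loss of the C3 proton to the hindered pyridine avoids a free enolate, so the retro-oxa-Michael ring opening that would racemise C2 should not occur.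

Step 4
Reactants: 7 5-bromo-2,4-dihydroxybenzaldehyde
Product: 8 4-(benzyloxy)-5-bromo-2-hydroxybenzaldehyde
Conditions: BnBr (1.05 equiv), CsHCO3, MeCN, 80 °C
Reagents that add atoms: benzyl bromide, BrCc1ccccc1
Why: Williamson etherification should be selective for the more acidic 4-OH, because the 2-OH is held in a hydrogen bond to the formyl group and is not deprotonated by a hydrogencarbonate base.

Step 5
Reactants: 8 4-(benzyloxy)-5-bromo-2-hydroxybenzaldehyde
Product: 9 5-(benzyloxy)-4-bromo-2-(hydroxymethyl)phenol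
Conditions: NaBH4, THF/MeOH, 0 °C; aq NH4Cl
Reagents that add atoms: none
Why: Borohydride reduction of the aldehyde fixes C4'' at the alcohol level on a small molecule under cold, non-acidic conditions that spare the aryl bromide and do not ionise the benzylic hydroxyl.

Step 6
Reactants: 9 5-(benzyloxy)-4-bromo-2-(hydroxymethyl)phenol
Product: 10 7-(benzyloxy)-6-bromo-2,2-dimethyl-4H-1,3-benzodioxine
Conditions: 2,2-dimethoxypropane, PPTS (cat.), acetone, rt
Reagents that add atoms: 2,2-dimethoxypropane, COC(C)(C)OC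
Why: Acid-catalysed transacetalisation masks phenol and benzylic alcohol as one acetonide that tolerates base, palladium, borane and alkaline peroxide, where an aryl aldehyde would risk Dakin oxidation and over-reduction.

Step 7
Reactants: 10 7-(benzyloxy)-6-bromo-2,2-dimethyl-4H-1,3-benzodioxine; 6 (2S)-7-(benzyloxy)-2-[4-(benzyloxy)phenyl]-2H-chromen-4-yl trifluoromethanesulfonate
Product: 12 (2S)-7-(benzyloxy)-4-[7-(benzyloxy)-2,2-dimethyl-4H-1,3-benzodioxin-6-yl]-2-[4-(benzyloxy)phenyl]-2H-chromene, via aryl pinacol boronate 11 (not isolated)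
Conditions: 10 (1.3 equiv), B2pin2, Pd(dppf)Cl2 (3 mol%), KOAc, 1,4-dioxane, 85 °C; then 6, aq K3PO4, 60 °C, dark
Reagents that add atoms: bis(pinacolato)diboron, CC1(C)OB(OC1(C)C)B1OC(C)(C)C(C)(C)O1 (boron and pinacol of intermediate 11 only)
Why: Miyaura borylation of the aryl bromide followed in the same flask by Suzuki–Miyaura coupling with the enol triflate forms the C4–C6'' bond without touching C2, and moderate temperature with exclusion of light guards the 2H-chromene against electrocyclic ring opening.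

Step 8
Reactants: 12 (2S)-7-(benzyloxy)-4-[7-(benzyloxy)-2,2-dimethyl-4H-1,3-benzodioxin-6-yl]-2-[4-(benzyloxy)phenyl]-2H-chromene
Product: 14 (2R,3S,4S)-7-(benzyloxy)-4-[7-(benzyloxy)-2,2-dimethyl-4H-1,3-benzodioxin-6-yl]-2-[4-(benzyloxy)phenyl]chroman-3-ol, via C3 alkylborane 13 (not isolated)
Conditions: BH3·THF, THF, 0 °C to rt; then NaOH, H2O2, H2O, 0 °C to rt
Reagents that add atoms: hydrogen peroxide, OO (oxygen of the 3-OH); borane–tetrahydrofuran, B.C1CCOC1 (boron of intermediate 13 only)
Why: Brown hydroboration–oxidation places boron on C3 and hydrogen on the diaryl-substituted C4 in a syn addition on the face opposite the 2-aryl group, and oxidation with retention should give the 2,3-trans-3,4-trans flavan-3-ol (C3 and C4 set by substrate control from C2).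

Step 9
Reactants: 14 (2R,3S,4S)-7-(benzyloxy)-4-[7-(benzyloxy)-2,2-dimethyl-4H-1,3-benzodioxin-6-yl]-2-[4-(benzyloxy)phenyl]chroman-3-ol
Product: 15 (2R,3S,4S)-7-(benzyloxy)-4-[2-(benzyloxy)-4-hydroxy-5-(hydroxymethyl)phenyl]-2-[4-(benzyloxy)phenyl]chroman-3-ol
Conditions: AcOH/THF/H2O (3:1:1), 40 °C
Reagents that add atoms: none
Why: Mild aqueous acid hydrolysis of the acetal releases the salicyl alcohol, the large excess of water returning any transient methide to the alcohol, while benzyl ethers and the C4–aryl bond of this 5-deoxy flavan are stable to acetic acid.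

Step 10
Reactants: 16 3,4-bis(benzyloxy)benzaldehyde
Product: 17 1,2-bis(benzyloxy)-4-ethynylbenzene
Conditions: dimethyl (1-diazo-2-oxopropyl)phosphonate, K2CO3, MeOH/THF, rt
Reagents that add atoms: dimethyl (1-diazo-2-oxopropyl)phosphonate, COP(=O)(OC)C(=[N+]=[N-])C(C)=O
Why: Seyferth–Gilbert homologation in the Ohira–Bestmann variant converts the aryl aldehyde into the terminal alkyne under mild carbonate base.

Step 11
Reactants: 17 1,2-bis(benzyloxy)-4-ethynylbenzene
Product: 18 (Z)-2-[3,4-bis(benzyloxy)phenyl]ethenyl acetate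
Conditions: AcOH (1.5 equiv), Ru(methallyl)2(dppb) (2 mol%), toluene, 60 °C
Reagents that add atoms: acetic acid, CC(=O)O
Why: Ruthenium-catalysed anti-Markovnikov hydro-acyloxylation of a terminal alkyne through a vinylidene complex places the acetate on the terminal carbon and should give the Z enol ester under catalyst control.

Step 12
Reactants: 15 (2R,3S,4S)-7-(benzyloxy)-4-[2-(benzyloxy)-4-hydroxy-5-(hydroxymethyl)phenyl]-2-[4-(benzyloxy)phenyl]chroman-3-ol; 18 (Z)-2-[3,4-bis(benzyloxy)phenyl]ethenyl acetate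
Product: 20 (2S,3S)-7-(benzyloxy)-6-{(2R,3S,4S)-7-(benzyloxy)-2-[4-(benzyloxy)phenyl]-3-hydroxychroman-4-yl}-2-[3,4-bis(benzyloxy)phenyl]chroman-3-yl acetate, via o-quinone methide 19 (not isolated)
Conditions: the appropriate enantiomer of 3,3'-bis(2,4,6-triisopropylphenyl)-BINOL N-triflylphosphoramide (5 mol%), 18 (2.5 equiv), 5 Å MS, toluene, 0 °C to rt, slow addition of 15
Reagents that add atoms: none
Why: Proposed new method: the chiral acid ionises the salicyl alcohol of 15 to the methylene o-quinone methide 19 (O1''=C8a''–C4a''=C4''), held as a hydrogen-bonded contact ion pair with the phosphoramide anion, and the electron-rich Z-alkene 18 adds across O1'' and C4'' in an inverse-electron-demand oxa-[4+2] that restores the aromatic ring. The closest known chemistry is the acid- or heat-induced hetero-Diels–Alder of salicyl-alcohol-derived o-quinone methides with styrenes, enol ethers and enol esters, together with confined-chiral-acid hetero-[4+2] additions of simple styrenes to unsubstituted methylene heterodienes; catalyst control of the alkene face on an unsubstituted methide beside remote stereocentres has not been shown and is the new element. The lower pyran closes as a six-membered ring by concerted, asynchronous cycloaddition, C3''–C4'' leading and O1''–C2'' following (a 6-exo-trig capture of the benzylic cation by O1'' in the stepwise limit). C2'' and C3'' are set together: their cis relation comes from suprafacial addition to the Z alkene, their absolute sense (2''S,3''S) from the chiral counter-anion bound at O1'', and C4'' is not stereogenic, so endo/exo selection does not matter. The step needs the acetoxy-bearing carbon to be the nucleophilic one, which the 4-alkoxyphenyl group secures by stabilising positive charge at C2'' far better than the weakly donating acyloxy group could at C3'', and the 7''-benzyloxy group para to C4'' lets the methide form under mild acid.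

Step 13
Reactants: 20 (2S,3S)-7-(benzyloxy)-6-{(2R,3S,4S)-7-(benzyloxy)-2-[4-(benzyloxy)phenyl]-3-hydroxychroman-4-yl}-2-[3,4-bis(benzyloxy)phenyl]chroman-3-yl acetate
Product: 21 (2R,3S,4S)-7-(benzyloxy)-4-{(2S,3S)-7-(benzyloxy)-2-[3,4-bis(benzyloxy)phenyl]-3-hydroxychroman-6-yl}-2-[4-(benzyloxy)phenyl]chroman-3-ol
Conditions: K2CO3 (0.3 equiv), MeOH/THF, rt
Reagents that add atoms: none
Why: Base-catalysed transesterification (Zemplén-type methanolysis) removes the acetate while all phenols are still benzylated, so no phenoxide is present that could open a pyran ring and epimerise C2 or C2''.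

Step 14
Reactants: 21 (2R,3S,4S)-7-(benzyloxy)-4-{(2S,3S)-7-(benzyloxy)-2-[3,4-bis(benzyloxy)phenyl]-3-hydroxychroman-6-yl}-2-[4-(benzyloxy)phenyl]chroman-3-ol
Product: 22 (2R,3S,4R)-4-[(2S,3S)-2-(3,4-dihydroxyphenyl)-3,7-dihydroxychroman-6-yl]-2-(4-hydroxyphenyl)chroman-3,7-diol
Conditions: H2 (1 atm), Pd(OH)2/C, THF/MeOH, rt
Reagents that add atoms: none
Why: Catalytic hydrogenolysis over Pearlman's catalyst at ambient pressure should cleave the five benzyl ethers under neutral conditions and leave the benzylic pyran C–O bonds and all five stereocentres intact.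

**Compound list**

1 | 1-[4-(benzyloxy)-2-hydroxyphenyl]ethan-1-one | CC(=O)c1ccc(OCc2ccccc2)cc1O | starting material
2 | (E)-1-[4-(benzyloxy)-2-hydroxyphenyl]-3-(dimethylamino)prop-2-en-1-one | CN(C)/C=C/C(=O)c1ccc(OCc2ccccc2)cc1O | intermediate (not isolated)
3 | 7-(benzyloxy)-4H-chromen-4-one | O=c1ccoc2cc(OCc3ccccc3)ccc12 | intermediate
4 | [4-(benzyloxy)phenyl]boronic acid | OB(O)c1ccc(OCc2ccccc2)cc1 | starting material
5 | (2S)-7-(benzyloxy)-2-[4-(benzyloxy)phenyl]chroman-4-one | O=C1C[C@@H](c2ccc(OCc3ccccc3)cc2)Oc2cc(OCc3ccccc3)ccc12 | intermediate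
6 | (2S)-7-(benzyloxy)-2-[4-(benzyloxy)phenyl]-2H-chromen-4-yl trifluoromethanesulfonate | O=S(=O)(OC1=C[C@@H](c2ccc(OCc3ccccc3)cc2)Oc2cc(OCc3ccccc3)ccc12)C(F)(F)F | intermediate
7 | 5-bromo-2,4-dihydroxybenzaldehyde | O=Cc1cc(Br)c(O)cc1O | starting material
8 | 4-(benzyloxy)-5-bromo-2-hydroxybenzaldehyde | O=Cc1cc(Br)c(OCc2ccccc2)cc1O | intermediate
9 | 5-(benzyloxy)-4-bromo-2-(hydroxymethyl)phenol | OCc1cc(Br)c(OCc2ccccc2)cc1O | intermediate
10 | 7-(benzyloxy)-6-bromo-2,2-dimethyl-4H-1,3-benzodioxine | CC1(C)OCc2cc(Br)c(OCc3ccccc3)cc2O1 | intermediate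
11 | 2-[7-(benzyloxy)-2,2-dimethyl-4H-1,3-benzodioxin-6-yl]-4,4,5,5-tetramethyl-1,3,2-dioxaborolane | CC1(C)OCc2cc(B3OC(C)(C)C(C)(C)O3)c(OCc3ccccc3)cc2O1 | intermediate (not isolated)
12 | (2S)-7-(benzyloxy)-4-[7-(benzyloxy)-2,2-dimethyl-4H-1,3-benzodioxin-6-yl]-2-[4-(benzyloxy)phenyl]-2H-chromene | CC1(C)OCc2cc(C3=C[C@@H](c4ccc(OCc5ccccc5)cc4)Oc4cc(OCc5ccccc5)ccc34)c(OCc3ccccc3)cc2O1 | intermediate
13 | C3 alkylborane of 12: BH2 on C3 trans to the 2-aryl group, hydrogen on C4 cis to boron | c9ccccc9COc1ccc([C@H]2Oc3cc(OCc9ccccc9)ccc3[C@@H](c3cc4c(cc3OCc9ccccc9)OC(C)(C)OC4)[C@@H]2B)cc1 | intermediate (not isolated)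
14 | (2R,3S,4S)-7-(benzyloxy)-4-[7-(benzyloxy)-2,2-dimethyl-4H-1,3-benzodioxin-6-yl]-2-[4-(benzyloxy)phenyl]chroman-3-ol | c9ccccc9COc1ccc([C@H]2Oc3cc(OCc9ccccc9)ccc3[C@@H](c3cc4c(cc3OCc9ccccc9)OC(C)(C)OC4)[C@@H]2O)cc1 | intermediate
15 | (2R,3S,4S)-7-(benzyloxy)-4-[2-(benzyloxy)-4-hydroxy-5-(hydroxymethyl)phenyl]-2-[4-(benzyloxy)phenyl]chroman-3-ol | c9ccccc9COc1ccc([C@H]2Oc3cc(OCc9ccccc9)ccc3[C@@H](c3cc(CO)c(O)cc3OCc9ccccc9)[C@@H]2O)cc1 | intermediate
16 | 3,4-bis(benzyloxy)benzaldehyde | O=Cc1ccc(OCc2ccccc2)c(OCc2ccccc2)c1 | starting material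
17 | 1,2-bis(benzyloxy)-4-ethynylbenzene | C#Cc1ccc(OCc2ccccc2)c(OCc2ccccc2)c1 | intermediate
18 | (Z)-2-[3,4-bis(benzyloxy)phenyl]ethenyl acetate | CC(=O)O/C=C\c1ccc(OCc2ccccc2)c(OCc2ccccc2)c1 | intermediate
19 | 3-(benzyloxy)-4-{(2R,3S,4S)-7-(benzyloxy)-2-[4-(benzyloxy)phenyl]-3-hydroxychroman-4-yl}-6-methylidenecyclohexa-2,4-dien-1-one | c9ccccc9COc1ccc([C@H]2Oc3cc(OCc9ccccc9)ccc3[C@@H](C3=CC(=C)C(=O)C=C3OCc9ccccc9)[C@@H]2O)cc1 | intermediate (not isolated)
20 | (2S,3S)-7-(benzyloxy)-6-{(2R,3S,4S)-7-(benzyloxy)-2-[4-(benzyloxy)phenyl]-3-hydroxychroman-4-yl}-2-[3,4-bis(benzyloxy)phenyl]chroman-3-yl acetate | c9ccccc9COc1ccc([C@H]2Oc3cc(OCc9ccccc9)ccc3[C@@H](c3cc4c(cc3OCc9ccccc9)O[C@@H](c3ccc(OCc9ccccc9)c(OCc9ccccc9)c3)[C@@H](OC(C)=O)C4)[C@@H]2O)cc1 | intermediate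
21 | (2R,3S,4S)-7-(benzyloxy)-4-{(2S,3S)-7-(benzyloxy)-2-[3,4-bis(benzyloxy)phenyl]-3-hydroxychroman-6-yl}-2-[4-(benzyloxy)phenyl]chroman-3-ol | c9ccccc9COc1ccc([C@H]2Oc3cc(OCc9ccccc9)ccc3[C@@H](c3cc4c(cc3OCc9ccccc9)O[C@@H](c3ccc(OCc9ccccc9)c(OCc9ccccc9)c3)[C@@H](O)C4)[C@@H]2O)cc1 | intermediate
22 | (2R,3S,4R)-4-[(2S,3S)-2-(3,4-dihydroxyphenyl)-3,7-dihydroxychroman-6-yl]-2-(4-hydroxyphenyl)chroman-3,7-diol | Oc1ccc([C@H]2Oc3cc(O)ccc3[C@@H](c3cc4c(cc3O)O[C@@H](c3ccc(O)c(O)c3)[C@@H](O)C4)[C@@H]2O)cc1 | target

**Count and risks**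

Total: 14 steps. Longest linear sequence: 9 steps (1, 2, 3, 7, 8, 9, 12, 13, 14; equally 4, 5, 6, 7, 8, 9, 12, 13, 14).

Step 12 is the most likely to fail. The catalyst may not distinguish the two alkene faces, the cis relation may erode if a stepwise cation pathway with acetoxy participation competes, and the methide may oligomerise. The fallback uses known chemistry and gives up face control. It sets out from 15, which is condensed with phenylboronic acid (toluene, azeotropic drying; the lone 3-OH is not engaged) to the 2-phenyl-4H-1,3,2-benzodioxaborin F1. Heating F1 with 18 (3 equiv) in toluene at 110–140 °C releases the same methide without acid, and the uncatalysed, concerted cycloaddition retains the alkene geometry. This should give 20 together with its (2''R,3''R) lower-unit diastereomer F2. The two are diastereomers because the upper unit is enantiopure, so preparative chromatography separates them. The fallback returns to the route at 20.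

Step 2 is second. Insertion into the electron-rich 7-alkoxychromone may be sluggish, the boronic acid may protodeboronate, or the enantioselectivity may be insufficient. The fallback sets out from 1. Claisen–Schmidt condensation with 4-(benzyloxy)benzaldehyde (KOH, EtOH) gives the 2'-hydroxychalcone F3, and NaOAc in refluxing EtOH cyclises it to the racemic flavanone F4. Preparative chromatography on a polysaccharide chiral phase then delivers 5 and the (2R)-flavanone F5, which can be recycled by base-induced ring opening and reclosure. The fallback returns at 5.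

Step 3 is third. The flavanone may open to the chalcone during triflation, which would also racemise C2, or enolisation may be incomplete. The fallback sets out from 5 and 10 and bypasses both the triflate and the coupling. Bromine–lithium exchange on 10 (n-BuLi, THF, −78 °C) and transmetalation with CeCl3 give a weakly basic aryl nucleophile, whose 1,2-addition to 5 should give the tertiary 4-arylflavan-4-ol F6. Dehydration with Burgess reagent (THF, 50 °C) then forms the C3=C4 alkene. The fallback returns at 12.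

Further compounds
F1 | step 12 | (2R,3S,4S)-7-(benzyloxy)-4-[7-(benzyloxy)-2-phenyl-4H-1,3,2-benzodioxaborin-6-yl]-2-[4-(benzyloxy)phenyl]chroman-3-ol | c9ccccc9COc1ccc([C@H]2Oc3cc(OCc9ccccc9)ccc3[C@@H](c3cc4c(cc3OCc9ccccc9)OB(c3ccccc3)OC4)[C@@H]2O)cc1
F2 | step 12 | (2R,3R)-7-(benzyloxy)-6-{(2R,3S,4S)-7-(benzyloxy)-2-[4-(benzyloxy)phenyl]-3-hydroxychroman-4-yl}-2-[3,4-bis(benzyloxy)phenyl]chroman-3-yl acetate | c9ccccc9COc1ccc([C@H]2Oc3cc(OCc9ccccc9)ccc3[C@@H](c3cc4c(cc3OCc9ccccc9)O[C@H](c3ccc(OCc9ccccc9)c(OCc9ccccc9)c3)[C@H](OC(C)=O)C4)[C@@H]2O)cc1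
F3 | step 2 | (E)-1-[4-(benzyloxy)-2-hydroxyphenyl]-3-[4-(benzyloxy)phenyl]prop-2-en-1-one | O=C(/C=C/c1ccc(OCc2ccccc2)cc1)c1ccc(OCc2ccccc2)cc1O
F4 | step 2 | racemic 7-(benzyloxy)-2-[4-(benzyloxy)phenyl]chroman-4-one | O=C1CC(c2ccc(OCc3ccccc3)cc2)Oc2cc(OCc3ccccc3)ccc12
F5 | step 2 | (2R)-7-(benzyloxy)-2-[4-(benzyloxy)phenyl]chroman-4-one | O=C1C[C@H](c2ccc(OCc3ccccc3)cc2)Oc2cc(OCc3ccccc3)ccc12
F6 | step 3 | (2S)-7-(benzyloxy)-4-[7-(benzyloxy)-2,2-dimethyl-4H-1,3-benzodioxin-6-yl]-2-[4-(benzyloxy)phenyl]chroman-4-ol (mixture at C4) | CC1(C)OCc2cc(C3(O)C[C@@H](c4ccc(OCc5ccccc5)cc4)Oc4cc(OCc5ccccc5)ccc34)c(OCc3ccccc3)cc2O1
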